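# Synthesis plan for (2S,3R,4R)-4-(3-hydroxy-4-methoxyphenyl)-6,7-dimethoxy-2,3-dimethyl-3,4-dihydronaphthalen-1(2H)-one (19)

Tetralone numbering is used throughout: C1 is the carbonyl carbon, then C2, C3, C4, C4a, C5–C8, C8a. Ring A is the dimethoxybenzo ring, ring B the carbocycle that holds the ketone, and ring C the pendant aryl group.

## The problem

Compound 19 is a 4-aryl-1-tetralone. Ring B (C1–C4, C4a, C8a) is fused to the dimethoxybenzene ring A and carries ring C, a 3-hydroxy-4-methoxyphenyl group, on C4 through a single bond. Ring B holds three contiguous stereocentres, C2 (S), C3 (R) and C4 (R); the two methyl groups are trans and the C3 methyl is cis to ring C.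

The three centres differ in kind. C2 is α to the ketone and can be equilibrated, and the target has the favoured arrangement (pseudoaxial aryl at C4, both methyl groups equatorial), so C2 needs no kinetic control. C4 is a diaryl methine with no neighbouring group to lean on and must be set in the absolute sense. C3 is neither acidic nor heteroatom-bearing, so it must be set kinetically, and C4 is the only nearby controller.

The main hazard is aromatisation. Any ring-B intermediate with a C2=C3 or C3=C4 double bond and a hydrogen on the remaining sp3 ring carbon can tautomerise to a 4-aryl-1-naphthol and lose all three centres. Further weak points are the doubly benzylic C4–H bond (acidic once an alkyne or alkene sits on C4), the free phenol of ring C, and the C6 methoxy group para to the ketone, which hot halide nucleophiles can dealkylate.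

The feature that opens the plan is that C2 is α to C1 and C3 bears a methyl group. C2 can be the nucleophilic carbon of a β-keto ester enol, and C3 with its methyl can be the two carbons of a terminal alkyne on C4. An enol–alkyne addition then closes C2–C3, leaves the future methyl as an exocyclic methylene and makes C2 quaternary, which blocks the path to the naphthol.

## Retrosynthesis

**19 from 16 (C2–carboxyl bond and two O–benzyl bonds).** The target is traced back to the benzyl β-keto ester 16, in which C2 is quaternary and the phenol is a benzyl ether. A benzyl ester is preferred to a methyl ester for two reasons. One hydrogenolysis frees both the phenol and the acid 17, which loses carbon dioxide to ketone 18. A dealkoxycarbonylation with hot halide, which would threaten the C6 methoxy group, is avoided. The forward step only has to equilibrate C2 of 18, and the thermodynamics favour 19.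

**16 from 15 (the two new C–H bonds at C3 and its methyl).** The C3 methyl is read as a hydrogenated exocyclic methylene, giving 15. The neighbouring option, conjugate addition of a methyl group to a C2=C3 enone, passes through intermediates that can aromatise; the methylene compound 15 cannot, because C2 is quaternary. The forward reaction must add hydrogen to the face opposite ring C without moving the double bond to C3=C4.

**15 from 14 (C2–C3, the key cut).** Opening C2–C3 gives the alkynyl β-keto ester 14. Cutting here rather than at C3–C4 or C1–C2 keeps the closure intramolecular and six-membered. It uses the acidity that the ketone confers on C2, and it leaves a precursor with a single fixed stereocentre (C4). The forward reaction needs carbon rather than oxygen attack on the alkyne, exo closure and an alkene that stays exocyclic.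

**14 from 13, and 13 from 9 and 10 (C1–C2).** The terminal alkyne 14 comes from its silyl derivative 13. The β-keto ester of 13 is cut at C1–C2 into nitrile 9 and benzyl 2-bromopropanoate 10, joined through the zinc enolate 11 and the enamino ester 12. A nitrile is chosen over a benzoate ester as the C1 precursor for three reasons:
- A zinc enolate is too weak a base to disturb the propargylic, doubly benzylic C4–H.
- A nitrile is not slowed by the bulky ortho substituent the way an electron-rich ester would be.
- A nitrile is the smallest ortho group to carry through the preceding coupling.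

**9 from 5 and 6 (C4–C4a).** The diaryl propargylic centre is cut between C4 and ring A. This gives the racemic propargylic bromide 5 and the arylzinc 8, made from bromonitrile 6 through the Grignard reagent 7. Cutting this bond rather than the C4–ring C bond puts the ortho substituent on the nucleophile and lets the electrophile come from a simple aldehyde. The forward reaction is an enantioconvergent nickel-catalysed arylation, so the stereochemistry of 5 is irrelevant.

**5 from 4, and 4 from 1 and 2.** Bromide 5 comes from alcohol 4, the adduct of the acetylide 3 (from ethynyltrimethylsilane 2) with aldehyde 1. All three starting materials (1, 6, 10) and the alkyne 2 are catalogue compounds.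

## Roads not taken

**Alternative 1:** The cut is at the two C–CH3 bonds, with C4 temporarily oxygenated.
- **Forward step.** The 4-aryl-4-silyloxy enone A1 would take a methyl group from Me2CuLi at C3 on the face away from ring C. The enolate would be trapped by MeI at C2, trans to the new methyl, to give A2. Ionic reduction of the C4–O bond (hydride arriving anti to the C3 methyl) and debenzylation would then lead to 19.
- **Merits.** Both methyl groups and two stereocentres arise in one flask, ring B comes ready-made, and the 2,3-trans relation is set directly. In this part it is shorter than the chosen plan, which needs a hydrogenation and a separate C2 equilibration.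
- **Weak points.** An enantioenriched tertiary diaryl carbinol is no easier to make than C4 itself. The cuprate must choose between an aryl and a silyloxy group on the same carbon, and silyloxy groups often direct anti to themselves. C4 is destroyed on ionisation and must be reset by C3, while the C4 cation has a C3 hydrogen whose loss leads to the naphthol.
- **Comparison.** The chosen plan makes C4 once as a C–H centre and never ionises it, and passes through no intermediate that can aromatise. In return it accepts more steps.

**Alternative 2:** The cut is C3–C4.
- **Forward step.** The aryl tiglyl ketone A3 would be deprotonated at its diarylmethane CH2 by solid KOH in the presence of a chiral quaternary ammonium salt. The resulting dienolate, an oxy-ortho-quinodimethane, would close by disrotatory 6π electrocyclisation. Protonation at C2 would give A4, the benzyl ether of 19.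
- **Merits.** Ring B and the C3/C4 pair form in one step from an achiral ketone, and the cis relation follows from alkene geometry in a concerted event. That is a firmer basis for relative configuration than the substrate-controlled hydrogenation of the chosen plan. If it worked it would need roughly half the steps.
- **Weak points.** The γ-hydrogens of the tiglyl unit compete with the benzylic CH2 for the base. The α-methyl group and the ortho substituent twist the triene out of the conformation it needs. The absolute sense would rest on an ion pair steering a pericyclic closure of an all-carbon triene, a substrate class for which this mode of induction is not established. Any uncatalysed closure is racemic.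
- **Comparison.** The chosen plan sets the absolute configuration by a catalytic reaction of a known class and closes ring B by a precedented reaction type.

**Alternative 3:** The cut is C1–C2 and C3–C4, a [4+2] disconnection.
- **Forward step.** Irradiation of aldehyde A5 at 365 nm with Ti(OiPr)4 and a TADDOL ligand would give the E-dienol, which would add methyl angelate A6 endo to give the all-cis hydroxy ester A7. Oxidation of the C1 carbinol would give A8, the methyl ester counterpart of 16.
- **Merits.** Two C–C bonds and ring B form convergently from two simple pieces. C3 and C4 are fixed by suprafacial addition, the C2 ester gives the same protection against aromatisation, and no delicate propargylic centre is carried. In convergence and step count it is better than the chosen plan.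
- **Weak points.** A6 is a trisubstituted, α,β-dialkyl acrylate and a poor dienophile for a short-lived photoenol. A monodentate ester binds the titanium template weakly, so induction is doubtful. Energy transfer from the excited aldehyde can isomerise A6 to its E isomer and scramble C3. The ester of A8 would have to be removed by hot halide.
- **Comparison.** The chosen plan closes ring B intramolecularly and does not depend on the reactivity of a weak dienophile. It sets C4 by a catalytic step of a known class, and it uses a benzyl ester that leaves under neutral conditions.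

Key step: step 6

Assumption: the antipode of the pybox ligand that delivers (R)-9 is used; both antipodes are available, so the sense of induction only decides which one is taken.

Remark: C2 in 13–18 is a mixture of epimers and is drawn without configuration. The C4 descriptor reads S in 15 and R elsewhere because the CIP ranking of the C3 branch changes; the spatial arrangement is the same throughout.

## Route

Step 1
Reactants: 1 3-(benzyloxy)-4-methoxybenzaldehyde; 2 ethynyltrimethylsilane
Product: 4 rac-1-[3-(benzyloxy)-4-methoxyphenyl]-3-(trimethylsilyl)prop-2-yn-1-ol, via lithium (trimethylsilyl)acetylide 3 (not isolated)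
Conditions: 2, n-BuLi, THF, −78 °C; then 1, −78 to 0 °C; H2O
Reagents that add atoms: none
Why: 1,2-Addition of a lithium acetylide to a non-enolisable aryl aldehyde; the carbinol is racemic on purpose because the C–C coupling in step 3 is enantioconvergent.

Step 2
Reactants: 4 rac-1-[3-(benzyloxy)-4-methoxyphenyl]-3-(trimethylsilyl)prop-2-yn-1-ol
Product: 5 rac-{3-[3-(benzyloxy)-4-methoxyphenyl]-3-bromoprop-1-yn-1-yl}trimethylsilane
Conditions: PBr3 (0.4 equiv), pyridine (cat.), Et2O, 0 °C; aqueous work-up, used crude
Reagents that add atoms: phosphorus tribromide, BrP(Br)Br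
Why: Bromination of an activated benzylic–propargylic alcohol through its phosphite ester; the silyl group blocks attack at the alkyne terminus, and the labile bromide is carried on without chromatography.

Step 3
Reactants: 5 rac-{3-[3-(benzyloxy)-4-methoxyphenyl]-3-bromoprop-1-yn-1-yl}trimethylsilane; 6 2-bromo-4,5-dimethoxybenzonitrile
Product: 9 2-[(1R)-1-[3-(benzyloxy)-4-methoxyphenyl]-3-(trimethylsilyl)prop-2-yn-1-yl]-4,5-dimethoxybenzonitrile, via (2-cyano-4,5-dimethoxyphenyl)magnesium chloride 7 (not isolated), via (2-cyano-4,5-dimethoxyphenyl)zinc bromide 8 (not isolated)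
Conditions: 6, iPrMgCl·LiCl, THF, 0 °C; ZnBr2; then 5, NiCl2·glyme (10 mol%), 2,6-bis(3a,8a-dihydro-8H-indeno[1,2-d]oxazol-2-yl)pyridine (one antipode, 13 mol%), glyme/THF, −20 °C
Reagents that add atoms: none
Why: Enantioconvergent nickel-catalysed Negishi arylation of a racemic secondary propargylic bromide: halogen abstraction from 5 gives a planar benzylic–propargylic radical, the chiral aryl–nickel–pybox complex captures it and reductive elimination forms C4–C4a under ligand control, so both enantiomers of 5 should funnel to (R)-9. The ortho nitrile speeds the Br/Mg exchange, is tolerated by zinc and is the smallest group that can later become C1.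

Step 4
Reactants: 9 2-[(1R)-1-[3-(benzyloxy)-4-methoxyphenyl]-3-(trimethylsilyl)prop-2-yn-1-yl]-4,5-dimethoxybenzonitrile; 10 benzyl 2-bromopropanoate
Product: 13 benzyl 3-{2-[(1R)-1-[3-(benzyloxy)-4-methoxyphenyl]-3-(trimethylsilyl)prop-2-yn-1-yl]-4,5-dimethoxyphenyl}-2-methyl-3-oxopropanoate (C2 epimers), via benzyl 2-(bromozincio)propanoate 11 (not isolated), via Blaise enamino ester 12 (not isolated)
Conditions: Zn dust (activated), THF, reflux, slow addition of 10 (4 equiv); then 1 M HCl, THF, rt
Reagents that add atoms: water, O
Why: Blaise reaction: the zinc enolate 11 adds to the nitrile carbon and dilute acid hydrolyses the zinc-bound enamino ester 12 to the β-keto ester. The Reformatsky reagent is too weak a base to remove the propargylic C4–H, so C4 should be kept, and C2 forms as a mixture that is of no consequence.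

Step 5
Reactants: 13 benzyl 3-{2-[(1R)-1-[3-(benzyloxy)-4-methoxyphenyl]-3-(trimethylsilyl)prop-2-yn-1-yl]-4,5-dimethoxyphenyl}-2-methyl-3-oxopropanoate
Product: 14 benzyl 3-{2-[(1R)-1-[3-(benzyloxy)-4-methoxyphenyl]prop-2-yn-1-yl]-4,5-dimethoxyphenyl}-2-methyl-3-oxopropanoate (C2 epimers)
Conditions: TBAF, AcOH (1:1), THF, 0 °C
Reagents that add atoms: none
Why: Fluoride-induced protodesilylation of an alkynylsilane; the AcOH buffer keeps the medium near neutral, so the propargylic C4–H should not be removed, no allene should form and the benzyl ester is untouched.

Step 6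
Reactants: 14 benzyl 3-{2-[(1R)-1-[3-(benzyloxy)-4-methoxyphenyl]prop-2-yn-1-yl]-4,5-dimethoxyphenyl}-2-methyl-3-oxopropanoate
Product: 15 benzyl (4S)-4-[3-(benzyloxy)-4-methoxyphenyl]-6,7-dimethoxy-2-methyl-3-methylidene-1-oxo-1,2,3,4-tetrahydronaphthalene-2-carboxylate (C2 epimers)
Conditions: In(NTf2)3 (5 mol%), toluene (0.05 M), 80 °C
Reagents that add atoms: none
Why: In(NTf2)3 (trivalent indium) binds the β-keto ester as a chelate and, with loss of HNTf2, forms an indium enolate; the terminal alkyne coordinates to the same metal, C2 and indium add cis across the triple bond, and protonolysis of the alkenylindium by HNTf2 releases the exocyclic methylene and the catalyst. The closest known reaction type is the indium-catalysed Conia-ene cycloisomerisation of α-substituted alkynyl β-keto esters, which forms quaternary carbons and six-membered 2-methylenecycloalkanone carboxylates. Ring B closes in the 6-exo-dig mode with the enol double bond inside the forming ring, and the benzo unit holds C1 and C4 at the right distance. The only new stereocentre is the quaternary C2; it is not controlled and need not be, since it is erased in step 8, while C4 is untouched because no base is present. The step needs carbon rather than oxygen attack, exo rather than endo closure and an alkene that stays exocyclic. Carbon attack is secured by the chelated enolate, which delivers C2 in a cis-addition that the carbonyl oxygen cannot follow. Exo closure follows from the polarisation of the terminal alkyne toward its internal carbon (C3). The alkene should stay in place because protonation at the methylene carbon would put a cation next to the doubly acylated C2.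

Step 7
Reactants: 15 benzyl (4S)-4-[3-(benzyloxy)-4-methoxyphenyl]-6,7-dimethoxy-2-methyl-3-methylidene-1-oxo-1,2,3,4-tetrahydronaphthalene-2-carboxylate
Product: 16 benzyl (3R,4R)-4-[3-(benzyloxy)-4-methoxyphenyl]-6,7-dimethoxy-2,3-dimethyl-1-oxo-1,2,3,4-tetrahydronaphthalene-2-carboxylate (C2 epimers)
Conditions: H2 (4 atm), RhCl(PPh3)3 (10 mol%), toluene/EtOH, rt
Reagents that add atoms: none
Why: Homogeneous hydrogenation of a 1,1-disubstituted alkene with RhCl(PPh3)3, which does not cleave benzyl groups and gives little double-bond migration. The C4 aryl group is pseudoaxial (it avoids H5 and the methylene group), so hydrogen should add to the opposite face and the new C3 methyl ends cis to the aryl group, (3R). In either C2 epimer the face syn to the aryl group carries the aryl group plus one C2 substituent and the other face only one C2 substituent.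

Step 8
Reactants: 16 benzyl (3R,4R)-4-[3-(benzyloxy)-4-methoxyphenyl]-6,7-dimethoxy-2,3-dimethyl-1-oxo-1,2,3,4-tetrahydronaphthalene-2-carboxylate
Product: 19 (2S,3R,4R)-4-(3-hydroxy-4-methoxyphenyl)-6,7-dimethoxy-2,3-dimethyl-3,4-dihydronaphthalen-1(2H)-one, via beta-keto acid 17 (not isolated), via C2-epimeric tetralone 18 (not isolated)
Conditions: H2 (1 atm), Pd/C (10%), EtOAc, rt; filter, 50 °C; then K2CO3, MeOH, rt
Reagents that add atoms: none
Why: Hydrogenolysis frees the phenol and the β-keto acid 17, which loses CO2 on gentle warming to give ketone 18 as a C2 mixture. Base equilibration through the enolate should move it to the isomer with the C2 methyl equatorial, trans to the C3 methyl and away from the pseudoaxial C4 aryl group, which is (2S)-19; C3 and C4 are not acidic under these conditions.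

## Compound list

1 | 3-(benzyloxy)-4-methoxybenzaldehyde (O-benzylisovanillin) | COc1ccc(C=O)cc1OCc1ccccc1 | starting material
2 | ethynyltrimethylsilane | C#C[Si](C)(C)C | starting material
3 | lithium (trimethylsilyl)acetylide | [Li]C#C[Si](C)(C)C | intermediate
4 | rac-1-[3-(benzyloxy)-4-methoxyphenyl]-3-(trimethylsilyl)prop-2-yn-1-ol | COc1ccc(C(O)C#C[Si](C)(C)C)cc1OCc1ccccc1 | intermediate
5 | rac-{3-[3-(benzyloxy)-4-methoxyphenyl]-3-bromoprop-1-yn-1-yl}trimethylsilane | COc1ccc(C(Br)C#C[Si](C)(C)C)cc1OCc1ccccc1 | intermediate
6 | 2-bromo-4,5-dimethoxybenzonitrile | COc1cc(Br)c(C#N)cc1OC | starting material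
7 | (2-cyano-4,5-dimethoxyphenyl)magnesium chloride | COc1cc([Mg]Cl)c(C#N)cc1OC | intermediate
8 | (2-cyano-4,5-dimethoxyphenyl)zinc bromide | COc1cc([Zn]Br)c(C#N)cc1OC | intermediate
9 | 2-[(1R)-1-[3-(benzyloxy)-4-methoxyphenyl]-3-(trimethylsilyl)prop-2-yn-1-yl]-4,5-dimethoxybenzonitrile | COc1ccc([C@H](c2cc(OC)c(OC)cc2C#N)C#C[Si](C)(C)C)cc1OCc1ccccc1 | intermediate
10 | benzyl 2-bromopropanoate (racemic) | CC(Br)C(=O)OCc1ccccc1 | starting material
11 | benzyl 2-(bromozincio)propanoate (Reformatsky reagent) | CC([Zn]Br)C(=O)OCc1ccccc1 | intermediate
12 | benzyl 3-amino-3-{2-[(1R)-1-[3-(benzyloxy)-4-methoxyphenyl]-3-(trimethylsilyl)prop-2-yn-1-yl]-4,5-dimethoxyphenyl}-2-methylprop-2-enoate (Blaise enamino ester, zinc-bound in the flask) | COc1ccc([C@H](c2cc(OC)c(OC)cc2C(N)=C(C)C(=O)OCc2ccccc2)C#C[Si](C)(C)C)cc1OCc1ccccc1 | intermediate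
13 | benzyl 3-{2-[(1R)-1-[3-(benzyloxy)-4-methoxyphenyl]-3-(trimethylsilyl)prop-2-yn-1-yl]-4,5-dimethoxyphenyl}-2-methyl-3-oxopropanoate (C2 epimers) | COc1ccc([C@H](c2cc(OC)c(OC)cc2C(=O)C(C)C(=O)OCc2ccccc2)C#C[Si](C)(C)C)cc1OCc1ccccc1 | intermediate
14 | benzyl 3-{2-[(1R)-1-[3-(benzyloxy)-4-methoxyphenyl]prop-2-yn-1-yl]-4,5-dimethoxyphenyl}-2-methyl-3-oxopropanoate (C2 epimers) | COc1ccc([C@H](c2cc(OC)c(OC)cc2C(=O)C(C)C(=O)OCc2ccccc2)C#C)cc1OCc1ccccc1 | intermediate
15 | benzyl (4S)-4-[3-(benzyloxy)-4-methoxyphenyl]-6,7-dimethoxy-2-methyl-3-methylidene-1-oxo-1,2,3,4-tetrahydronaphthalene-2-carboxylate (C2 epimers) | COc1ccc([C@@H]2c3cc(OC)c(OC)cc3C(=O)C(C)(C(=O)OCc3ccccc3)C2=C)cc1OCc1ccccc1 | intermediate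
16 | benzyl (3R,4R)-4-[3-(benzyloxy)-4-methoxyphenyl]-6,7-dimethoxy-2,3-dimethyl-1-oxo-1,2,3,4-tetrahydronaphthalene-2-carboxylate (C2 epimers) | COc1ccc([C@@H]2c3cc(OC)c(OC)cc3C(=O)C(C)(C(=O)OCc3ccccc3)[C@@H]2C)cc1OCc1ccccc1 | intermediate
17 | (3R,4R)-4-(3-hydroxy-4-methoxyphenyl)-6,7-dimethoxy-2,3-dimethyl-1-oxo-1,2,3,4-tetrahydronaphthalene-2-carboxylic acid (C2 epimers) | COc1ccc([C@@H]2c3cc(OC)c(OC)cc3C(=O)C(C)(C(=O)O)[C@@H]2C)cc1O | intermediate
18 | (3R,4R)-4-(3-hydroxy-4-methoxyphenyl)-6,7-dimethoxy-2,3-dimethyl-3,4-dihydronaphthalen-1(2H)-one, C2 epimer mixture | COc1ccc([C@@H]2c3cc(OC)c(OC)cc3C(=O)C(C)[C@@H]2C)cc1O | intermediate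
19 | (2S,3R,4R)-4-(3-hydroxy-4-methoxyphenyl)-6,7-dimethoxy-2,3-dimethyl-3,4-dihydronaphthalen-1(2H)-one | COc1ccc([C@@H]2c3cc(OC)c(OC)cc3C(=O)[C@@H](C)[C@@H]2C)cc1O | target

## Step count and least certain steps

Total step count: 8. Longest linear sequence: 8 steps (1 to 19); 6 enters at step 3 and 10 at step 4.

**Step 6 (key step).** The alkyne may be attacked by the ketone or enol oxygen instead of C2, giving a six-membered enol ether. The exocyclic double bond may migrate to C3–C4 under the Lewis and Brønsted acid, with loss of the C4 centre. Ring C may add to the activated alkyne, and the benzyl groups may be partly cleaved by the Lewis acid. All of these become possible whenever the alkyne is activated without the enolate taking part.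
Fallback: from 14, close the same bond by a one-electron path with Mn(OAc)3·2H2O (trivalent manganese) in degassed ethanol. The manganese enolate is oxidised to the C2 radical, which closes 6-exo-dig onto the alkyne, and the vinyl radical takes a hydrogen atom from ethanol. The oxygen cannot compete in this manifold. The sequence returns to the route at 15 and makes no new compound (F0).

**Step 3.** Enantioinduction may be insufficient, because the catalyst has to tell an aryl from an alkynyl substituent on a benzylic–propargylic radical. Transmetalation of the ortho-substituted arylzinc may be slow, and coupling at the alkyne terminus would give an allene.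
Fallback: from 5 and 8, form the same bond without induction using NiCl2·glyme and 4,4′-di-tert-butyl-2,2′-bipyridine to give the racemic nitrile F1. Separate the antipodes by preparative chromatography on a chiral stationary phase. The (R)-antipode is 9, where the route is rejoined, and the (S)-nitrile F2 is set aside.

**Step 7.** Facial selectivity may be poor if the C2 substituent on the face opposite the aryl group shields as strongly as the aryl group does. Turnover may be slow at an alkene flanked by a quaternary and a tertiary carbon. Metal hydride addition and elimination may move the double bond to C3–C4, which would erase C4.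
Fallback: from 15, reduce with diimide generated from 2-nitrobenzenesulfonyl hydrazide and Et3N in CH2Cl2 at rt. This metal-free, concerted syn transfer of two hydrogen atoms cannot migrate the alkene and is governed only by approach from the less hindered face. It returns to the route at 16 and makes no new compound (F0).

**Step 4.** Addition to the hindered, electron-rich nitrile may be incomplete while the Reformatsky reagent is consumed by self-condensation.
Fallback: from 9, reduce the nitrile with i-Bu2AlH in toluene at −78 °C and hydrolyse to 2-[(1R)-1-[3-(benzyloxy)-4-methoxyphenyl]-3-(trimethylsilyl)prop-2-yn-1-yl]-4,5-dimethoxybenzaldehyde F3. Add the zinc enolate 11 (Reformatsky reaction) to give the β-hydroxy ester F4, and oxidise with Dess–Martin periodinane. This returns to the route at 13.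

**Step 2.** The electron-rich benzylic–propargylic bromide may ionise, hydrolyse or alkylate another arene before it is coupled.
Fallback: from 4, acylate with methyl chloroformate and pyridine to the stable rac-1-[3-(benzyloxy)-4-methoxyphenyl]-3-(trimethylsilyl)prop-2-yn-1-yl methyl carbonate F5. Couple it with 8 under the nickel/pybox conditions used for propargylic oxygen leaving groups. This returns to the route at 9.

## Further compounds

F0 | step 6 | none | none
F1 | step 3 | rac-2-[1-[3-(benzyloxy)-4-methoxyphenyl]-3-(trimethylsilyl)prop-2-yn-1-yl]-4,5-dimethoxybenzonitrile | COc1ccc(C(c2cc(OC)c(OC)cc2C#N)C#C[Si](C)(C)C)cc1OCc1ccccc1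
F2 | step 3 | 2-[(1S)-1-[3-(benzyloxy)-4-methoxyphenyl]-3-(trimethylsilyl)prop-2-yn-1-yl]-4,5-dimethoxybenzonitrile | COc1ccc([C@@H](c2cc(OC)c(OC)cc2C#N)C#C[Si](C)(C)C)cc1OCc1ccccc1
F0 | step 7 | none | none
F3 | step 4 | 2-[(1R)-1-[3-(benzyloxy)-4-methoxyphenyl]-3-(trimethylsilyl)prop-2-yn-1-yl]-4,5-dimethoxybenzaldehyde | COc1ccc([C@H](c2cc(OC)c(OC)cc2C=O)C#C[Si](C)(C)C)cc1OCc1ccccc1
F4 | step 4 | benzyl 3-{2-[(1R)-1-[3-(benzyloxy)-4-methoxyphenyl]-3-(trimethylsilyl)prop-2-yn-1-yl]-4,5-dimethoxyphenyl}-3-hydroxy-2-methylpropanoate (diastereomer mixture) | COc1ccc([C@H](c2cc(OC)c(OC)cc2C(O)C(C)C(=O)OCc2ccccc2)C#C[Si](C)(C)C)cc1OCc1ccccc1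
F5 | step 2 | rac-1-[3-(benzyloxy)-4-methoxyphenyl]-3-(trimethylsilyl)prop-2-yn-1-yl methyl carbonate | COC(=O)OC(C#C[Si](C)(C)C)c1ccc(OC)c(OCc2ccccc2)c1
A1 | alternative 1 | (4R)-4-[3-(benzyloxy)-4-methoxyphenyl]-6,7-dimethoxy-4-[(triethylsilyl)oxy]naphthalen-1(4H)-one | COc1ccc([C@@]2(O[Si](CC)(CC)CC)c3cc(OC)c(OC)cc3C(=O)C=C2)cc1OCc1ccccc1
A2 | alternative 1 | (2S,3S,4R)-4-[3-(benzyloxy)-4-methoxyphenyl]-6,7-dimethoxy-2,3-dimethyl-4-[(triethylsilyl)oxy]-3,4-dihydronaphthalen-1(2H)-one | COc1ccc([C@@]2(O[Si](CC)(CC)CC)c3cc(OC)c(OC)cc3C(=O)[C@@H](C)[C@@H]2C)cc1OCc1ccccc1
A3 | alternative 2 | (E)-1-{2-[3-(benzyloxy)-4-methoxybenzyl]-4,5-dimethoxyphenyl}-2-methylbut-2-en-1-one | C/C=C(\C)C(=O)c1cc(OC)c(OC)cc1Cc1ccc(OC)c(OCc2ccccc2)c1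
A4 | alternative 2 | (2S,3R,4R)-4-[3-(benzyloxy)-4-methoxyphenyl]-6,7-dimethoxy-2,3-dimethyl-3,4-dihydronaphthalen-1(2H)-one | COc1ccc([C@@H]2c3cc(OC)c(OC)cc3C(=O)[C@@H](C)[C@@H]2C)cc1OCc1ccccc1
A5 | alternative 3 | 2-[3-(benzyloxy)-4-methoxybenzyl]-4,5-dimethoxybenzaldehyde | COc1ccc(Cc2cc(OC)c(OC)cc2C=O)cc1OCc1ccccc1
A6 | alternative 3 | methyl angelate, methyl (Z)-2-methylbut-2-enoate | C/C=C(/C)C(=O)OC
A7 | alternative 3 | methyl 4-[3-(benzyloxy)-4-methoxyphenyl]-1-hydroxy-6,7-dimethoxy-2,3-dimethyl-1,2,3,4-tetrahydronaphthalene-2-carboxylate, all-cis (1-OH, 2-CO2Me, 3-CH3 and 4-aryl on one face; C4 as in the target) | COc1ccc([C@@H]2c3cc(OC)c(OC)cc3[C@H](O)[C@@](C(=O)OC)(C)[C@@H]2C)cc1OCc1ccccc1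
A8 | alternative 3 | methyl 4-[3-(benzyloxy)-4-methoxyphenyl]-6,7-dimethoxy-2,3-dimethyl-1-oxo-1,2,3,4-tetrahydronaphthalene-2-carboxylate (ester, 3-CH3 and aryl cis; C3 and C4 as in 16) | COc1ccc([C@@H]2c3cc(OC)c(OC)cc3C(=O)[C@@](C(=O)OC)(C)[C@@H]2C)cc1OCc1ccccc1
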